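## Retrosynthetic overview

1. Target 12 ⇒ phosphonoacetate 10 + 3-hydroxybenzaldehyde 11 (HWE builds the E-cinnamate, no phenol protection); 10 ⇒ diol 8 by acylation of its only secondary OH.
2. Diol 8 ⇒ ketol 7 (4β-hydroxyeudesman-6-one); hydride from the α face sets the axial C–O.
3. Ketol 7 ⇒ diketone 6 by intramolecular aldol: the carbinol ring is closed last, and three centres are set by equilibration.
4. Diketone 6 ⇒ piperitone 1 (the isopropyl-bearing ring, bought) + masked 4-oxopentyl Grignard 3 from 2; a catalyst-controlled conjugate addition sets the quaternary methyl centre.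

Assumption: racemic piperitone 1 is used; its α-isopropyl centre is equilibrated in step 2, so only the catalyst-set quaternary centre decides which enantiomer is made.

## Route

Step 1
Reactants: 1 (±)-piperitone [(RS)-3-methyl-6-(propan-2-yl)cyclohex-2-en-1-one]; 2 2-(3-bromopropyl)-2-methyl-1,3-dioxolane
Product: 5 (2RS,5R)-5-methyl-5-[3-(2-methyl-1,3-dioxolan-2-yl)propyl]-2-(propan-2-yl)cyclohexan-1-one, via Grignard reagent 3 (not isolated), via magnesium enolate 4 (not isolated)
Conditions: 2, Mg, Et2O, reflux; then 1, Cu(OTf)2 (3 mol %), chiral C2-symmetric 4,5-diphenylimidazolinium salt (NHC precursor, 4 mol %, the antipode that gives 5R), Et2O, 0 °C; H2O quench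
Reagents that add atoms: none
Why: Cu–NHC-catalysed asymmetric conjugate addition of a Grignard reagent to a β,β-disubstituted cyclohexenone, in which the catalyst chooses the enone face and so sets the quaternary centre as 5R in both enantiomers of 1, while the remote, conformationally weakly biased C-2 centre is carried as a mixture because it is equilibrated in step 2.

Step 2
Reactants: 5 (2RS,5R)-5-methyl-5-[3-(2-methyl-1,3-dioxolan-2-yl)propyl]-2-(propan-2-yl)cyclohexan-1-one
Product: 7 (2S,4aR,8S,8aR)-8-hydroxy-4a,8-dimethyl-2-(propan-2-yl)octahydronaphthalen-1(2H)-one (4β-hydroxyeudesman-6-one), via diketone 6 (not isolated)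
Conditions: 2 M HCl, THF, rt; extractive work-up, crude 6 carried on; then KOH (0.3 equiv), MeOH, 0 °C → rt
Reagents that add atoms: water O
Why: Ketal hydrolysis followed by a reversible base-mediated intramolecular aldol (6-enolexo), in which only the C-6 enolate can close a fused six-membered ring and equilibration funnels the material to the most stable ketol, i.e. trans-decalin (H-8a anti to the angular methyl), equatorial isopropyl at C-2 (epimerisation α to the ketone) and equatorial 8-methyl with axial 8-OH, because the C-8 epimer would place a methyl 1,3-diaxial to the angular methyl.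

Step 3
Reactants: 7 (2S,4aR,8S,8aR)-8-hydroxy-4a,8-dimethyl-2-(propan-2-yl)octahydronaphthalen-1(2H)-one
Product: 8 (1R,2S,4aR,8S,8aS)-4a,8-dimethyl-2-(propan-2-yl)decahydronaphthalene-1,8-diol (eudesmane-4β,6β-diol)
Conditions: NaBH4, MeOH, 0 °C → rt
Reagents that add atoms: none
Why: Borohydride reduction under steric approach control, where the β face of the carbonyl is blocked by the syn-axial angular methyl and the axial 8-OH, so hydride adds from the α face and gives the axial 1-OH cis to both (the same sense as 6-oxo-5α-steroids giving 6β-alcohols).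

Step 4
Reactants: 8 (1R,2S,4aR,8S,8aS)-4a,8-dimethyl-2-(propan-2-yl)decahydronaphthalene-1,8-diol; 9 2-(diethoxyphosphoryl)acetic acid
Product: 10 (1R,2S,4aR,8S,8aS)-8-hydroxy-4a,8-dimethyl-2-(propan-2-yl)decahydronaphthalen-1-yl 2-(diethoxyphosphoryl)acetate
Conditions: 9 (1.5 equiv), DCC (1.5 equiv), DMAP (0.2 equiv), CH2Cl2, 0 °C → rt
Reagents that add atoms: none
Why: Steglich esterification in which the small, strongly activated phosphonoacetyl group reaches the hindered axial secondary alcohol while the tertiary alcohol stays inert, with no stereocentre touched.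

Step 5
Reactants: 10 (1R,2S,4aR,8S,8aS)-8-hydroxy-4a,8-dimethyl-2-(propan-2-yl)decahydronaphthalen-1-yl 2-(diethoxyphosphoryl)acetate; 11 3-hydroxybenzaldehyde
Product: 12 (1R,2S,4aR,8S,8aS)-8-hydroxy-4a,8-dimethyl-2-(propan-2-yl)decahydronaphthalen-1-yl (2E)-3-(3-hydroxyphenyl)prop-2-enoate (target)
Conditions: 11 (1.5 equiv), LiCl (3 equiv), DBU (3 equiv), MeCN, rt; aq. NH4Cl work-up
Reagents that add atoms: none
Why: Horner–Wadsworth–Emmons olefination under Masamune–Roush conditions gives the E-cinnamate, the meta-phenoxide formed in situ is not conjugated to the aldehyde and so does not stop the reaction, and the mild base leaves the ester, the tertiary alcohol and all stereocentres untouched.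

## Compound list

1 | (±)-piperitone, (RS)-3-methyl-6-(propan-2-yl)cyclohex-2-en-1-one | CC1=CC(=O)C(C(C)C)CC1 | starting material
2 | 2-(3-bromopropyl)-2-methyl-1,3-dioxolane | CC1(CCCBr)OCCO1 | starting material
3 | [3-(2-methyl-1,3-dioxolan-2-yl)propyl]magnesium bromide | CC1(CCC[Mg]Br)OCCO1 | intermediate
4 | bromomagnesium (3R,6RS)-3-methyl-3-[3-(2-methyl-1,3-dioxolan-2-yl)propyl]-6-(propan-2-yl)cyclohex-1-en-1-olate | CC(C)C1CC[C@@](C)(CCCC2(C)OCCO2)C=C1O[Mg]Br | intermediate
5 | (2RS,5R)-5-methyl-5-[3-(2-methyl-1,3-dioxolan-2-yl)propyl]-2-(propan-2-yl)cyclohexan-1-one (mixture of C-2 epimers) | CC(C)C1CC[C@@](C)(CCCC2(C)OCCO2)CC1=O | intermediate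
6 | (2RS,5R)-5-methyl-5-(4-oxopentyl)-2-(propan-2-yl)cyclohexan-1-one | CC(C)C1CC[C@@](C)(CCCC(C)=O)CC1=O | intermediate
7 | (2S,4aR,8S,8aR)-8-hydroxy-4a,8-dimethyl-2-(propan-2-yl)octahydronaphthalen-1(2H)-one (4β-hydroxyeudesman-6-one) | CC(C)[C@@H]1CC[C@@]2(C)CCC[C@](C)(O)[C@@H]2C1=O | intermediate
8 | (1R,2S,4aR,8S,8aS)-4a,8-dimethyl-2-(propan-2-yl)decahydronaphthalene-1,8-diol (eudesmane-4β,6β-diol) | CC(C)[C@@H]1CC[C@@]2(C)CCC[C@](C)(O)[C@@H]2[C@@H]1O | intermediate
9 | 2-(diethoxyphosphoryl)acetic acid | CCOP(=O)(CC(=O)O)OCC | starting material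
10 | (1R,2S,4aR,8S,8aS)-8-hydroxy-4a,8-dimethyl-2-(propan-2-yl)decahydronaphthalen-1-yl 2-(diethoxyphosphoryl)acetate | CC(C)[C@@H]1CC[C@@]2(C)CCC[C@](C)(O)[C@@H]2[C@@H]1OC(=O)CP(=O)(OCC)OCC | intermediate
11 | 3-hydroxybenzaldehyde | O=Cc1cccc(O)c1 | starting material
12 | (1R,2S,4aR,8S,8aS)-8-hydroxy-4a,8-dimethyl-2-(propan-2-yl)decahydronaphthalen-1-yl (2E)-3-(3-hydroxyphenyl)prop-2-enoate | CC(C)[C@@H]1CC[C@@]2(C)CCC[C@](C)(O)[C@@H]2[C@@H]1OC(=O)/C=C/c1cccc(O)c1 | target

## Step count and risks

Total step count: 5. Longest linear sequence: 5 steps (1/2 → 5 → 7 → 8 → 10 → 12).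

The three steps most likely to fail:

**Step 1.** The catalyst has to override the α′-isopropyl centre of racemic 1 on a hindered enone, and this is argued by analogy to 3-methylcyclohexenone, not shown on piperitone itself. A slow or poorly selective mismatched enantiomer would lower the ee of everything downstream. The fallback sets the quaternary centre on an achiral enone and adds the isopropyl group afterwards; it sets out from 2 (through Grignard reagent 3) and comes back at 5. Grignard 3 is added under the same Cu–NHC catalysis to commercial 3-methylcyclohex-2-en-1-one. This gives, through bromomagnesium (S)-3-methyl-3-[3-(2-methyl-1,3-dioxolan-2-yl)propyl]cyclohex-1-en-1-olate F1, the ketone (S)-3-methyl-3-[3-(2-methyl-1,3-dioxolan-2-yl)propyl]cyclohexan-1-one F2 (the same spatial arrangement as 5R in 5; only the CIP ranking changes). LDA in THF at −78 °C deprotonates on the side away from the quaternary carbon, and acetone traps the enolate as (5R)-2-(2-hydroxypropan-2-yl)-5-methyl-5-[3-(2-methyl-1,3-dioxolan-2-yl)propyl]cyclohexan-1-one F3. p-TsOH in benzene with water removal dehydrates it to (5R)-5-methyl-5-[3-(2-methyl-1,3-dioxolan-2-yl)propyl]-2-(propan-2-ylidene)cyclohexan-1-one F4, and H2 over Pd/C in EtOAc then gives 5.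

**Step 2.** The equilibrating aldol could stall at a bridged ketol (attack of the side-chain enolate on the ring ketone), give the C-8 epimer or a cis-fused isomer, or dehydrate.

**Step 4.** The axial secondary OH is flanked by the isopropyl group and is syn-axial to the angular methyl and the tertiary OH, so carbodiimide coupling may be slow and N-acylurea may form. The fallback uses a small acyl bromide and builds the phosphonate on the ester; it sets out from 8 and comes back at 10. Bromoacetyl bromide and pyridine in CH2Cl2 at −20 °C give (1R,2S,4aR,8S,8aS)-8-hydroxy-4a,8-dimethyl-2-(propan-2-yl)decahydronaphthalen-1-yl 2-bromoacetate F5, and a Michaelis–Arbuzov reaction with P(OEt)3 at 110 °C gives 10.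

## Further compounds

F1 | step 1 | bromomagnesium (S)-3-methyl-3-[3-(2-methyl-1,3-dioxolan-2-yl)propyl]cyclohex-1-en-1-olate | C1CC[C@@](C)(CCCC2(C)OCCO2)C=C1O[Mg]Br
F2 | step 1 | (S)-3-methyl-3-[3-(2-methyl-1,3-dioxolan-2-yl)propyl]cyclohexan-1-one | O=C1CCC[C@@](C)(CCCC2(C)OCCO2)C1
F3 | step 1 | (5R)-2-(2-hydroxypropan-2-yl)-5-methyl-5-[3-(2-methyl-1,3-dioxolan-2-yl)propyl]cyclohexan-1-one | CC(C)(O)C1CC[C@@](C)(CCCC2(C)OCCO2)CC1=O
F4 | step 1 | (5R)-5-methyl-5-[3-(2-methyl-1,3-dioxolan-2-yl)propyl]-2-(propan-2-ylidene)cyclohexan-1-one | CC(C)=C1CC[C@@](C)(CCCC2(C)OCCO2)CC1=O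
F5 | step 4 | (1R,2S,4aR,8S,8aS)-8-hydroxy-4a,8-dimethyl-2-(propan-2-yl)decahydronaphthalen-1-yl 2-bromoacetate | CC(C)[C@@H]1CC[C@@]2(C)CCC[C@](C)(O)[C@@H]2[C@@H]1OC(=O)CBr
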